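(The numbers of this flask are assumed.)

A small charge of G, 2.5 mol% of D, starts the chains in this flask, so I treat the D spent on starting as a correction and reckon the rest from the chains that stand.

    D + G → X + E (k1 = 0.696 /M/s)
    D → L (k2 = 0.0700 /s)
    G → J (k3 = 0.138 /s)
    2 G → G2 (k4 = 4.03 /M/s)
    D + X → E + X, rate k5*[X]*[D] (k5 = 19.0 /M/s)

D 0.62 M; G 2.5 mol%; time 10 s

- two of one species on the left: rate k times its square, two consumed each time
- the average divides the monomer in chains by the number of chains begun, living and dead together
- run time (flask): 10 s

1. whether the average number of monomer units in a chain (chains begun, living or dead) reaches 20 by 10 s (yes / no)
2. average number of monomer units in a chain (chains begun, living or dead) at 10 s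

At the start, each G in this flask goes to a chain at 0.432 /s, to J at 0.138 /s and to G2 at 0.125 /s. I therefore take the share of G that begins a chain as 62.1%. That costs 1.55% of the D, the correction I drop.

No step removes X, so I take D in this flask as falling pseudo-first-order, through the chains at 0.183 /s and to L at 0.0700 /s. The first is faster. Their quotient is the chain ratio, the rate at which standing chains take D over the rate at which D goes to L, and here it is 2.61. Of the D that reacts, a part 72.3% enters chains, which gives a first length of 42.9 at 10 s.

The weak link is that the chains do not stand from the first moment. They arrive over a lag of about 1.44 s, so I let D go to L alone for that long and run the chains for the remaining time. The length becomes 37.3, above the 20 wanted, so I commit to yes.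

The forecast says yes and 38, with “the rest lost to its decay and dimerisation”, and my length stands below it.

This flask gives yes and 38.8, with the length 20 reached at 3.22 s. At 10.0 s the half-life of D by the making of E is 3.9 s against 9.9 s by the loss to L, a quotient of 2.54 against the chain ratio of 2.61, and the flask holds E at 58.2% of the D charged and L at 31.0%.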